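**Retrosynthetic overview**
1. The target is traced back to its 6,8-dimethoxy lactone (BCl3 cleaves only the C8 methyl ether, peri to the lactone carbonyl), and this to an open hydroxy ester ketal (acid closes lactone ring B at O2–C1 and unmasks the side-chain ketone).
2. The strategy rests on ring A (C4a, C5, C6, C7, C8, C8a): oxygen on C6 and C8, the C1 carboxyl carbon on C8a and the C4 methylene on C4a. This 6-alkyl-2,4-dioxygenated benzoate pattern is cut at C8–C8a and C4a–C5 (Alder–Rickert) into 1,3-dimethoxycyclohexa-1,3-diene and a (5R)-5-hydroxyundec-2-ynoate.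
3. The ynoate comes from an (R)-epoxide and lithiated methyl propiolate; the epoxide from (R)-epichlorohydrin (source of C3) and a ketal Grignard reagent made from 6-bromohexanoyl chloride; the diene from 1,3-dimethoxybenzene by Birch reduction and conjugation.
4. Ring order: ring A by benzannulation first, then lactone ring B.

Key step: step 8

Remark: locants C1–C8a are those of isochroman-1-one; the base-equilibrated diene from step 7 is assumed to be used as obtained (13 with residual 12), only 13 taking part in step 8.

**Route**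

Step 1
Reactants: 1 6-bromohexanoyl chloride
Product: 2 10-bromodecan-5-one
Conditions: n-BuMgCl (1.0 equiv), Fe(acac)3 (3 mol %), THF, −78 °C
Reagents that add atoms: n-butylmagnesium chloride, CCCC[Mg]Cl
Why: Fe(acac)3-catalysed acylation of a Grignard reagent by an acid chloride is much faster at −78 °C than attack on the ketone formed or on the primary bromide, so the mono-ketone should result.

Step 2
Reactants: 2 10-bromodecan-5-one
Product: 3 2-(5-bromopentyl)-2-butyl-1,3-dioxolane
Conditions: HOCH2CH2OH, TsOH·H2O (cat.), PhMe, reflux, Dean–Stark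
Reagents that add atoms: ethylene glycol, OCCO
Why: Acid-catalysed ketalisation with azeotropic removal of water masks the ketone for the organometallic steps, and the primary bromide is inert to these conditions.

Step 3
Reactants: 3 2-(5-bromopentyl)-2-butyl-1,3-dioxolane; 4 (R)-epichlorohydrin
Product: 6 (2R)-8-(2-butyl-1,3-dioxolan-2-yl)-1-chlorooctan-2-ol, via ketal Grignard reagent 5 (not isolated)
Conditions: Mg, THF, 45 °C; then 4, CuI (10 mol %), −40 → −10 °C
Reagents that add atoms: none
Why: CuI-catalysed Grignard opening of the epoxide at its unsubstituted carbon leaves the C–O bond at the stereocentre and the C–Cl bond untouched, so the (R) configuration of 4 is carried into the chlorohydrin.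

Step 4
Reactants: 6 (2R)-8-(2-butyl-1,3-dioxolan-2-yl)-1-chlorooctan-2-ol
Product: 7 2-butyl-2-{6-[(2R)-oxiran-2-yl]hexyl}-1,3-dioxolane
Conditions: NaOH (powdered), Et2O, 23 °C
Reagents that add atoms: none
Why: Intramolecular Williamson etherification (halohydrin to epoxide) displaces chloride at the primary carbon while the oxygen stays on the stereocentre, so the epoxide keeps the (R) configuration.

Step 5
Reactants: 7 2-butyl-2-{6-[(2R)-oxiran-2-yl]hexyl}-1,3-dioxolane; 8 methyl propiolate
Product: 10 methyl (5R)-11-(2-butyl-1,3-dioxolan-2-yl)-5-hydroxyundec-2-ynoate, via methyl 3-lithiopropiolate 9 (not isolated)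
Conditions: 8 (3 equiv), n-BuLi, THF, −78 °C; BF3·OEt2 (3 equiv); then 7, −78 °C
Reagents that add atoms: none
Why: In this Yamaguchi–Hirao alkynylation the BF3-activated terminal epoxide is opened at its primary carbon by the lithium acetylide at −78 °C, a temperature at which the labile lithio ester and the dioxolane should survive, and the stereocentre is not a reaction site.

Step 6
Reactants: 11 1,3-dimethoxybenzene
Product: 12 1,5-dimethoxycyclohexa-1,4-diene
Conditions: Li, NH3 (l), t-BuOH, THF, −78 → −33 °C
Reagents that add atoms: none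
Why: Birch reduction of an arene with two donor groups leaves both methoxy groups on sp2 carbons and gives the 2,5-dihydro compound.

Step 7
Reactants: 12 1,5-dimethoxycyclohexa-1,4-diene
Product: 13 1,3-dimethoxycyclohexa-1,3-diene
Conditions: KOt-Bu (0.2 equiv), DMSO, 23 °C
Reagents that add atoms: none
Why: Base-catalysed prototropic isomerisation through the pentadienyl anion formed at the CH2 between the two methoxy-bearing carbons moves one double bond into conjugation under thermodynamic control and should give an equilibrium mixture in which 13 predominates.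

Step 8
Reactants: 10 methyl (5R)-11-(2-butyl-1,3-dioxolan-2-yl)-5-hydroxyundec-2-ynoate; 13 1,3-dimethoxycyclohexa-1,3-diene
Product: 15 methyl 2-[(2R)-8-(2-butyl-1,3-dioxolan-2-yl)-2-hydroxyoctyl]-4,6-dimethoxybenzoate, via bicyclo[2.2.2]octadiene adduct 14 (not isolated)
Conditions: 13 (4 equiv), neat, acid-free sealed tube, 180 °C
Reagents that add atoms: none
Why: A thermal normal-demand [4+2] cycloaddition of the electron-rich diene 13 to the electron-poor triple bond of 10 gives the bicyclo[2.2.2]octa-2,5-diene 14, which at the same temperature expels its C7–C8 ethano bridge as ethylene by retro-[4+2] reaction (Alder–Rickert reaction), aromatisation making the loss irreversible. The closest known reaction type is the Alder–Rickert benzannulation of 1,3-dimethoxycyclohexa-1,3-diene with alk-2-ynoates to 6-alkyl-2,4-dimethoxybenzoates. Ring A is closed by intermolecular cycloaddition (bonds C8–C8a and C4a–C5) followed by cycloreversion, so its six atoms and four substituents are fixed in one operation. No stereocentre is created in 15: the bridgehead centres of 14, formed as a diastereomer mixture, vanish on aromatisation, and the (R)-carbinol is a spectator. The step needs regioselectivity, which the diene secures because its unsubstituted terminus (C4 of 13), activated by both methoxy groups, carries the largest HOMO coefficient and bonds to the ynoate β-carbon, so the ester lands between the C8 methoxy group and the side chain. It also needs the free hydroxyl and the dioxolane to stay passive, which the acid-free melt should allow, and any hydroxy ester that lactonises in the melt converges with 15 in step 9.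

Step 9
Reactants: 15 methyl 2-[(2R)-8-(2-butyl-1,3-dioxolan-2-yl)-2-hydroxyoctyl]-4,6-dimethoxybenzoate
Product: 16 (3R)-6,8-dimethoxy-3-(7-oxoundecyl)-3,4-dihydro-1H-isochromen-1-one
Conditions: 2 M HCl, THF, 50 °C
Reagents that add atoms: water, O
Why: Acid hydrolysis of the dioxolane frees the ketone, and acid-catalysed intramolecular transesterification by the C3 hydroxyl closes the six-membered lactone with loss of methanol; the C3–O bond is not broken, so (R) is kept.

Step 10
Reactants: 16 (3R)-6,8-dimethoxy-3-(7-oxoundecyl)-3,4-dihydro-1H-isochromen-1-one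
Product: 17 (3R)-8-hydroxy-6-methoxy-3-(7-oxoundecyl)-3,4-dihydro-1H-isochromen-1-one
Conditions: BCl3 (3 equiv), CH2Cl2, −78 → 0 °C
Reagents that add atoms: none
Why: In this chelation-controlled ether cleavage BCl3 binds between the lactone carbonyl and the peri C8 methoxy oxygen and removes only that methyl group, while the C6 methyl ether, the lactone and the ketone should survive at low temperature.

**Compound list**
1 | 6-bromohexanoyl chloride | O=C(Cl)CCCCCBr | starting material
2 | 10-bromodecan-5-one | CCCCC(=O)CCCCCBr | intermediate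
3 | 2-(5-bromopentyl)-2-butyl-1,3-dioxolane | CCCCC1(CCCCCBr)OCCO1 | intermediate
4 | (R)-epichlorohydrin | ClC[C@H]1CO1 | starting material
5 | [5-(2-butyl-1,3-dioxolan-2-yl)pentyl]magnesium bromide | CCCCC1(CCCCC[Mg]Br)OCCO1 | intermediate
6 | (2R)-8-(2-butyl-1,3-dioxolan-2-yl)-1-chlorooctan-2-ol | CCCCC1(OCCO1)CCCCCC[C@@H](O)CCl | intermediate
7 | 2-butyl-2-{6-[(2R)-oxiran-2-yl]hexyl}-1,3-dioxolane | CCCCC1(OCCO1)CCCCCC[C@@H]2CO2 | intermediate
8 | methyl propiolate | C#CC(=O)OC | starting material
9 | methyl 3-lithiopropiolate | [Li]C#CC(=O)OC | intermediate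
10 | methyl (5R)-11-(2-butyl-1,3-dioxolan-2-yl)-5-hydroxyundec-2-ynoate | CCCCC1(OCCO1)CCCCCC[C@@H](O)CC#CC(=O)OC | intermediate
11 | 1,3-dimethoxybenzene | COc1cccc(OC)c1 | starting material
12 | 1,5-dimethoxycyclohexa-1,4-diene | COC1=CCC=C(OC)C1 | intermediate
13 | 1,3-dimethoxycyclohexa-1,3-diene | COC1=CC(OC)=CCC1 | intermediate
14 | methyl 3-[(2R)-8-(2-butyl-1,3-dioxolan-2-yl)-2-hydroxyoctyl]-1,5-dimethoxybicyclo[2.2.2]octa-2,5-diene-2-carboxylate (bridgehead diastereomers) | COC12CCC(C(OC)=C1)C(C[C@H](O)CCCCCCC3(CCCC)OCCO3)=C2C(=O)OC | intermediate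
15 | methyl 2-[(2R)-8-(2-butyl-1,3-dioxolan-2-yl)-2-hydroxyoctyl]-4,6-dimethoxybenzoate | CCCCC1(OCCO1)CCCCCC[C@@H](O)Cc2cc(OC)cc(OC)c2C(=O)OC | intermediate
16 | (3R)-6,8-dimethoxy-3-(7-oxoundecyl)-3,4-dihydro-1H-isochromen-1-one | CCCCC(=O)CCCCCC[C@@H]1Cc2cc(OC)cc(OC)c2C(=O)O1 | intermediate
17 | (3R)-8-hydroxy-6-methoxy-3-(7-oxoundecyl)-3,4-dihydro-1H-isochromen-1-one | CCCCC(=O)CCCCCC[C@@H]1Cc2cc(OC)cc(O)c2C(=O)O1 | target

**Step count**
Total: 10 steps. Longest linear sequence: 8 steps (steps 1, 2, 3, 4, 5, 8, 9, 10); steps 6 and 7 form the diene branch.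

**Steps most likely to fail**

Step 8. The β-alkyl ynoate may add too slowly at a temperature where the diene aromatises or oligomerises, and the free hydroxyl may add to the enol ether, so conversion may stay low. Fallback: ring A is taken from a ready-made arene instead of being built. It sets out from epoxide 7, which is opened at its terminal carbon by commercial 3,5-dimethoxyphenylmagnesium chloride with CuI catalysis (THF, −30 °C) to give (2R)-8-(2-butyl-1,3-dioxolan-2-yl)-1-(3,5-dimethoxyphenyl)octan-2-ol F1. NBS in MeCN at 0 °C should brominate the ring position ortho to the side chain and para to a methoxy group, giving (2R)-1-(2-bromo-3,5-dimethoxyphenyl)-8-(2-butyl-1,3-dioxolan-2-yl)octan-2-ol F2. Carbonylation with Pd(OAc)2 and Xantphos (CO 1 atm, Et3N, PhMe, 100 °C), the side-chain hydroxyl trapping the acylpalladium species, closes the lactone to (3R)-3-[6-(2-butyl-1,3-dioxolan-2-yl)hexyl]-6,8-dimethoxy-3,4-dihydro-1H-isochromen-1-one F3. Hydrolysis of the ketal of F3 with 2 M HCl in THF brings the sequence back to the route at 16.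

Step 5. The lithio ester may decompose before it opens the epoxide, and BF3 may attack the dioxolane, so the epoxide may be recovered or the ketal lost. Fallback: a thermally stable dianion is used without Lewis acid. It sets out from 7, which is opened by dilithium propiolate (propiolic acid, 2 equiv n-BuLi, THF/HMPA, −40 → 23 °C); after acidification to pH 4 this gives (5R)-11-(2-butyl-1,3-dioxolan-2-yl)-5-hydroxyundec-2-ynoic acid F4. Alkylation of the carboxylate with MeI and KHCO3 in DMF, which leaves the secondary alcohol alone, comes back to the route at 10.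

Step 7. Conjugation may stop short at the equilibrium, and the enol ethers may lose methanol to aromatics or hydrolyse on work-up, so too little reactive diene may reach step 8. Fallback: the diene is made by kinetic enolate silylation instead of isomerisation. Commercial 3-methoxycyclohex-2-en-1-one is deprotonated at the α′ carbon with LDA (THF, −78 °C) and silylated with TMSCl to 1-methoxy-3-(trimethylsilyloxy)cyclohexa-1,3-diene F5. The fallback sets out from 10, which is heated with excess F5; cycloaddition with the same regiochemistry gives methyl 3-[(2R)-8-(2-butyl-1,3-dioxolan-2-yl)-2-hydroxyoctyl]-1-methoxy-5-(trimethylsilyloxy)bicyclo[2.2.2]octa-2,5-diene-2-carboxylate F6. Loss of ethylene from F6 gives methyl 2-[(2R)-8-(2-butyl-1,3-dioxolan-2-yl)-2-hydroxyoctyl]-6-methoxy-4-[(trimethylsilyl)oxy]benzoate F7. Methanolysis of the aryl silyl ether (MeOH, cat. KF) gives methyl 2-[(2R)-8-(2-butyl-1,3-dioxolan-2-yl)-2-hydroxyoctyl]-4-hydroxy-6-methoxybenzoate F8. Methylation of the phenol with MeI and K2CO3 in acetone at 23 °C comes back to the route at 15.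

**Further compounds**
F1 | step 8 | (2R)-8-(2-butyl-1,3-dioxolan-2-yl)-1-(3,5-dimethoxyphenyl)octan-2-ol | CCCCC1(OCCO1)CCCCCC[C@@H](O)Cc2cc(OC)cc(OC)c2
F2 | step 8 | (2R)-1-(2-bromo-3,5-dimethoxyphenyl)-8-(2-butyl-1,3-dioxolan-2-yl)octan-2-ol | CCCCC1(OCCO1)CCCCCC[C@@H](O)Cc2cc(OC)cc(OC)c2Br
F3 | step 8 | (3R)-3-[6-(2-butyl-1,3-dioxolan-2-yl)hexyl]-6,8-dimethoxy-3,4-dihydro-1H-isochromen-1-one | CCCCC1(OCCO1)CCCCCC[C@@H]2Cc3cc(OC)cc(OC)c3C(=O)O2
F4 | step 5 | (5R)-11-(2-butyl-1,3-dioxolan-2-yl)-5-hydroxyundec-2-ynoic acid | CCCCC1(OCCO1)CCCCCC[C@@H](O)CC#CC(=O)O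
F5 | step 7 | 1-methoxy-3-(trimethylsilyloxy)cyclohexa-1,3-diene | COC1=CC(O[Si](C)(C)C)=CCC1
F6 | step 7 | methyl 3-[(2R)-8-(2-butyl-1,3-dioxolan-2-yl)-2-hydroxyoctyl]-1-methoxy-5-(trimethylsilyloxy)bicyclo[2.2.2]octa-2,5-diene-2-carboxylate | COC12CCC(C(O[Si](C)(C)C)=C1)C(C[C@H](O)CCCCCCC3(CCCC)OCCO3)=C2C(=O)OC
F7 | step 7 | methyl 2-[(2R)-8-(2-butyl-1,3-dioxolan-2-yl)-2-hydroxyoctyl]-6-methoxy-4-[(trimethylsilyl)oxy]benzoate | CCCCC1(OCCO1)CCCCCC[C@@H](O)Cc2cc(O[Si](C)(C)C)cc(OC)c2C(=O)OC
F8 | step 7 | methyl 2-[(2R)-8-(2-butyl-1,3-dioxolan-2-yl)-2-hydroxyoctyl]-4-hydroxy-6-methoxybenzoate | CCCCC1(OCCO1)CCCCCC[C@@H](O)Cc2cc(O)cc(OC)c2C(=O)OC
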